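**Retrosynthetic overview**

1. Target 17 has ring A (benzene: C1 CH2OH, C2 H, C3 Br, C4 OH, C5 OH, C6 CH2 to ring B) and ring B (3-bromo-4-hydroxyphenyl). The endgame converts the C1 ester of benzoate 15 into CH2OH and its three aryl methyl ethers into phenols.
2. Key disconnection: ring A bonds C3–C4 and C5–C6. The feature used is that the segment C3(Br)–C2(H)–C1(ester)–C6(arylmethyl) is the diene of 3-bromo-2-pyrone-5-carboxylate 9, while the adjacent oxygen-bearing carbons C4 and C5 are the two carbons of ketene silyl acetal 12; only CO2 and Me3SiOH are lost.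
3. Pyrone 9 comes from C3 bromination of pyrone 7; 7 from β-keto ester 4 and methyl propiolate (Michael addition, enol lactonisation); 4 from arylacetic acid 1 and Meldrum's acid.
4. Ring order: ring B is bought with 1; the pyrone ring is built in step 2 and is converted into ring A in step 5.

Key step: step 5

Remark: the target has no stereocentre; the transient compounds 8, 13 and 14 are racemic and are drawn as one enantiomer, and their stereocentres vanish within the same step.

**Route**

Step 1
Reactants: 1 3-bromo-4-methoxyphenylacetic acid; 2 Meldrum's acid (2,2-dimethyl-1,3-dioxane-4,6-dione)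
Product: 4 methyl 4-(3-bromo-4-methoxyphenyl)-3-oxobutanoate, via acyl Meldrum's acid 3 (not isolated)
Conditions: DCC (1.1 equiv), DMAP (1.5 equiv), CH2Cl2, 0 → 25 °C; 1 M HCl wash; then MeOH, 65 °C
Reagents that add atoms: methanol, CO
Why: DCC activates the acid for C-acylation of Meldrum's acid (DMAP as acyl-transfer base), and hot methanol then opens 3 with loss of acetone and CO2 to the β-keto ester (Oikawa–Yonemitsu β-keto ester synthesis), which leaves the aryl bromide and aryl ether untouched.

Step 2
Reactants: 4 methyl 4-(3-bromo-4-methoxyphenyl)-3-oxobutanoate; 5 methyl propiolate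
Product: 7 methyl 6-(3-bromo-4-methoxybenzyl)-2-oxo-2H-pyran-5-carboxylate, via acylglutaconate 6 (not isolated)
Conditions: KOtBu (10 mol %), THF, 0 → 25 °C; then TsOH·H2O (20 mol %), PhMe, 110 °C
Reagents that add atoms: none
Why: The C2 carbanion of 4 adds to the ynoate (Michael addition) to give 6, whose ketone enol oxygen then acylates on the unsaturated ester under acid with loss of methanol (enol lactonisation, after E/Z equilibration through the glutaconate tautomers); acid is chosen for ring closure so that O-acylation, not base-induced carbocyclisation through the benzylic carbon, should prevail.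

Step 3
Reactants: 7 methyl 6-(3-bromo-4-methoxybenzyl)-2-oxo-2H-pyran-5-carboxylate
Product: 9 methyl 3-bromo-6-(3-bromo-4-methoxybenzyl)-2-oxo-2H-pyran-5-carboxylate, via trans-dibromide 8 (not isolated)
Conditions: Br2 (1.05 equiv), CH2Cl2, 0 °C, dark; then Et3N (1.5 equiv), 0 → 25 °C
Reagents that add atoms: bromine, BrBr
Why: Bromine attacks the pyrone at C3 and adds across C3=C4, and Et3N then removes H-3 (alpha to the lactone carbonyl) with loss of the C4 bromide (addition–elimination bromination of 2-pyrones); ring B should not compete in CH2Cl2 without a Lewis acid because its only free position ortho to the methoxy group lies meta to its bromine.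

Step 4
Reactants: 10 methyl methoxyacetate
Product: 12 (Z)-1,2-dimethoxy-1-(trimethylsilyloxy)ethene, via lithium enolate 11 (not isolated)
Conditions: LiN(iPr)2 (1.05 equiv), THF, −78 °C; then Me3SiCl, −78 → 25 °C; distillation
Reagents that add atoms: chlorotrimethylsilane, C[Si](C)(C)Cl
Why: Deprotonation of the α-alkoxy ester gives the lithium-chelated enolate 11 with the enolate oxygen cis to the 2-methoxy group, and O-silylation gives the Z ketene silyl acetal (standard ketene silyl acetal formation).

Step 5
Reactants: 9 methyl 3-bromo-6-(3-bromo-4-methoxybenzyl)-2-oxo-2H-pyran-5-carboxylate; 12 (Z)-1,2-dimethoxy-1-(trimethylsilyloxy)ethene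
Product: 15 methyl 5-bromo-2-(3-bromo-4-methoxybenzyl)-3,4-dimethoxybenzoate, via bridged lactone 13 (not isolated), via dihydroarene 14 (not isolated)
Conditions: 12 (3 equiv), iPr2NEt (0.2 equiv), PhMe, 60 → 110 °C, sealed tube
Reagents that add atoms: none
Why: The electron-poor diene of 9 (pyrone C3=C4–C5=C6, lowered by the lactone carbonyl, the ester and the bromine) and the electron-rich alkene of 12 combine in an inverse-electron-demand (4+2) cycloaddition, strongly asynchronous with the CH(OMe) carbon bonding to pyrone C6 and the acetal carbon to C3, to give the 2-oxabicyclo[2.2.2]octenone 13; retro-(4+2) loss of CO2 then gives dihydroarene 14 and 1,2-elimination of trimethylsilanol gives 15. The closest known reactions are the cycloadditions of 2-pyrone-5-carboxylates and of 3-bromo-2-pyrones with ketene acetals (1,1-dimethoxyethene, 1,1,2-trimethoxyethene) and silyl enol ethers, which give benzoates after loss of CO2 and an alcohol or silanol. Ring A is closed intermolecularly by the cycloaddition, which forms its C3–C4 and C5–C6 bonds, and is released from the bicycle by the cycloreversion. No stereocentre remains, since the four of 13 and the two of 14 are erased on aromatisation, so endo/exo selectivity is irrelevant. Orientation needs no control because each dienophile carbon brings its own methoxy group, so the opposite regioisomeric adduct would lead to the same benzoate. The one selectivity required, loss of silanol and not methanol from the mixed acetal carbon, is secured under these acid-free conditions by the Z geometry of 12, which leaves H-3 of 14 anti to the 4-silyloxy group, and by silanolate being the better leaving group; any share that kept the silyloxy group would appear as the C4 phenol and would still converge on 16 in step 6.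

Step 6
Reactants: 15 methyl 5-bromo-2-(3-bromo-4-methoxybenzyl)-3,4-dimethoxybenzoate
Product: 16 methyl 5-bromo-2-(3-bromo-4-hydroxybenzyl)-3,4-dihydroxybenzoate
Conditions: BBr3 (5 equiv), CH2Cl2, −78 → 0 °C; then ice/H2O
Reagents that add atoms: none
Why: BBr3 coordinates to each aryl ether oxygen and bromide removes the methyl group by SN2 (Lewis-acid cleavage of aryl methyl ethers), while at 0 °C or below the methyl ester, the diarylmethane link and the aryl bromides should survive.

Step 7
Reactants: 16 methyl 5-bromo-2-(3-bromo-4-hydroxybenzyl)-3,4-dihydroxybenzoate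
Product: 17 6-bromo-3-(3-bromo-4-hydroxybenzyl)-4-(hydroxymethyl)benzene-1,2-diol
Conditions: iBu2AlH (7 equiv, PhMe solution), THF, −78 → 0 °C; then KNaC4H4O6 (aq.)
Reagents that add atoms: none
Why: iBu2AlH first converts the three phenols into ArOAl(iBu)2 groups with loss of H2 and then reduces the ester to the primary alkoxide (hydride reduction of an ester), the aryl bromides being inert at 0 °C and the near-neutral tartrate work-up sparing the acid-labile para-hydroxybenzylic alcohol.

**Compound list**

1 | 3-bromo-4-methoxyphenylacetic acid | COc1ccc(CC(=O)O)cc1Br | starting material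
2 | Meldrum's acid (2,2-dimethyl-1,3-dioxane-4,6-dione) | CC1(C)OC(=O)CC(=O)O1 | starting material
3 | 5-[2-(3-bromo-4-methoxyphenyl)-1-hydroxyethylidene]-2,2-dimethyl-1,3-dioxane-4,6-dione (acyl Meldrum's acid, enol form) | COc1ccc(CC(O)=C2C(=O)OC(C)(C)OC2=O)cc1Br | intermediate (not isolated)
4 | methyl 4-(3-bromo-4-methoxyphenyl)-3-oxobutanoate | COC(=O)CC(=O)Cc1ccc(OC)c(Br)c1 | intermediate
5 | methyl propiolate | C#CC(=O)OC | starting material
6 | dimethyl (2E)-4-[(3-bromo-4-methoxyphenyl)acetyl]pent-2-enedioate (racemic, configurationally labile at C4) | COC(=O)/C=C/C(C(=O)OC)C(=O)Cc1ccc(OC)c(Br)c1 | intermediate (not isolated)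
7 | methyl 6-(3-bromo-4-methoxybenzyl)-2-oxo-2H-pyran-5-carboxylate | O=C1OC(Cc2ccc(OC)c(Br)c2)=C(C(=O)OC)C=C1 | intermediate
8 | methyl (3S*,4S*)-3,4-dibromo-6-(3-bromo-4-methoxybenzyl)-2-oxo-3,4-dihydro-2H-pyran-5-carboxylate (racemic trans-dibromide, one enantiomer drawn) | O=C1OC(Cc2ccc(OC)c(Br)c2)=C(C(=O)OC)[C@H](Br)[C@H]1Br | intermediate (not isolated)
9 | methyl 3-bromo-6-(3-bromo-4-methoxybenzyl)-2-oxo-2H-pyran-5-carboxylate | O=C1OC(Cc2ccc(OC)c(Br)c2)=C(C(=O)OC)C=C1Br | intermediate
10 | methyl methoxyacetate | COCC(=O)OC | starting material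
11 | lithium 1,2-dimethoxyethen-1-olate (enolate oxygen cis to the 2-methoxy group) | CO/C=C(/OC)[O-].[Li+] | intermediate (not isolated)
12 | (Z)-1,2-dimethoxy-1-(trimethylsilyloxy)ethene | CO/C=C(/OC)O[Si](C)(C)C | intermediate
13 | methyl 4-bromo-1-(3-bromo-4-methoxybenzyl)-7,8-dimethoxy-3-oxo-8-(trimethylsilyloxy)-2-oxabicyclo[2.2.2]oct-5-ene-6-carboxylate (racemic; 7-methoxy and 8-silyloxy cis to each other and syn to the C5=C6 bridge; one enantiomer drawn) | O=C1O[C@@]2(Cc3ccc(OC)c(Br)c3)C(C(=O)OC)=C[C@]1(Br)[C@](OC)(O[Si](C)(C)C)[C@@H]2OC | intermediate (not isolated)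
14 | methyl 5-bromo-2-(3-bromo-4-methoxybenzyl)-3,4-dimethoxy-4-(trimethylsilyloxy)cyclohexa-1,5-diene-1-carboxylate (racemic; 3-methoxy cis to 4-silyloxy; one enantiomer drawn) | COC(=O)C1=C(Cc2ccc(OC)c(Br)c2)[C@@H](OC)[C@@](OC)(O[Si](C)(C)C)C(Br)=C1 | intermediate (not isolated)
15 | methyl 5-bromo-2-(3-bromo-4-methoxybenzyl)-3,4-dimethoxybenzoate | COC(=O)c1cc(Br)c(OC)c(OC)c1Cc1ccc(OC)c(Br)c1 | intermediate
16 | methyl 5-bromo-2-(3-bromo-4-hydroxybenzyl)-3,4-dihydroxybenzoate | COC(=O)c1cc(Br)c(O)c(O)c1Cc1ccc(O)c(Br)c1 | intermediate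
17 | 6-bromo-3-(3-bromo-4-hydroxybenzyl)-4-(hydroxymethyl)benzene-1,2-diol | OCc1cc(Br)c(O)c(O)c1Cc1ccc(O)c(Br)c1 | target

**Step count**

Total: 7 steps. Longest linear sequence: 6 steps (steps 1, 2, 3, 5, 6, 7); step 4 is a one-step branch.

**Steps most likely to fail**

Step 5. Both new bonds are made to fully substituted pyrone carbons (C3 with its bromine, C6 with the arylmethyl group) by a trisubstituted dienophile. The cycloaddition may therefore be slower than O-to-C silyl migration or adventitious hydrolysis of 12, and the dihydroarene may divide between the silanol and methanol exits. The fallback sets out from 9 and returns at 15. Compound 9 would be heated in mesitylene at 140 °C with 1,1,2-trimethoxyethene F1, a known, distillable ketene dimethyl acetal of the class established for turning 2-pyrones into 1,2-dimethoxyarenes. It carries no silyl group and tolerates long heating. Its adduct, methyl 4-bromo-1-(3-bromo-4-methoxybenzyl)-7,8,8-trimethoxy-3-oxo-2-oxabicyclo[2.2.2]oct-5-ene-6-carboxylate F2, should lose CO2 to methyl 5-bromo-2-(3-bromo-4-methoxybenzyl)-3,4,4-trimethoxycyclohexa-1,5-diene-1-carboxylate F3. The only aromatising exit of F3 is loss of methanol, which gives 15.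

Step 3. Electrophilic bromine may be diverted to ring B (the free position ortho to its methoxy group) or to the doubly activated methylene at pyrone C6, or the dibromide may not eliminate cleanly towards the C3 bromide. The fallback sets out from 7 and returns at 15, with the ring A bromine introduced after the cycloaddition. Compound 7 would be heated with 12 (PhMe, iPr2NEt, 110 °C) to give methyl 1-(3-bromo-4-methoxybenzyl)-7,8-dimethoxy-3-oxo-8-(trimethylsilyloxy)-2-oxabicyclo[2.2.2]oct-5-ene-6-carboxylate F4, which should lose CO2 to methyl 2-(3-bromo-4-methoxybenzyl)-3,4-dimethoxy-4-(trimethylsilyloxy)cyclohexa-1,5-diene-1-carboxylate F5, and this should lose silanol to methyl 2-(3-bromo-4-methoxybenzyl)-3,4-dimethoxybenzoate F6. Bromination of F6 with N-bromosuccinimide in MeCN should then take place at ring A C5, giving 15. That position is ortho to the C4 methoxy group (the only one able to lie in the ring plane), para to the benzylic carbon and meta to the ester. C6 is ortho to the ester and is served only by the twisted C3 methoxy group, and ring B is deactivated by its bromine.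

Step 7. The tris-phenoxide formed from 16 and iBu2AlH may be poorly soluble and its ester, para to a phenoxide oxygen, sluggish. Forcing the reduction risks ionisation of the para-oxido benzylic alkoxide to a quinone methide, with over-reduction to the methyl compound or oligomerisation on work-up. The fallback sets out from 16 and returns at 17. Silylation (tBuMe2SiCl, imidazole, DMF, 25 °C) would give methyl 5-bromo-2-[3-bromo-4-(tert-butyldimethylsilyloxy)benzyl]-3,4-bis(tert-butyldimethylsilyloxy)benzoate F7. Reduction of this ordinary, soluble ester (iBu2AlH, CH2Cl2, −78 °C) would give {5-bromo-2-[3-bromo-4-(tert-butyldimethylsilyloxy)benzyl]-3,4-bis(tert-butyldimethylsilyloxy)phenyl}methanol F8. Buffered desilylation (Bu4NF, AcOH, THF, 0 °C) would then release 17.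

**Further compounds**

F1 | step 5 | 1,1,2-trimethoxyethene | COC=C(OC)OC
F2 | step 5 | methyl 4-bromo-1-(3-bromo-4-methoxybenzyl)-7,8,8-trimethoxy-3-oxo-2-oxabicyclo[2.2.2]oct-5-ene-6-carboxylate (racemic; 7-methoxy syn to the C5=C6 bridge; one enantiomer drawn) | O=C1O[C@@]2(Cc3ccc(OC)c(Br)c3)C(C(=O)OC)=C[C@]1(Br)C(OC)(OC)[C@@H]2OC
F3 | step 5 | methyl 5-bromo-2-(3-bromo-4-methoxybenzyl)-3,4,4-trimethoxycyclohexa-1,5-diene-1-carboxylate (racemic; one enantiomer drawn) | COC(=O)C1=C(Cc2ccc(OC)c(Br)c2)[C@@H](OC)C(OC)(OC)C(Br)=C1
F4 | step 3 | methyl 1-(3-bromo-4-methoxybenzyl)-7,8-dimethoxy-3-oxo-8-(trimethylsilyloxy)-2-oxabicyclo[2.2.2]oct-5-ene-6-carboxylate (racemic; 7-methoxy and 8-silyloxy cis and syn to the C5=C6 bridge; one enantiomer drawn) | O=C1O[C@@]2(Cc3ccc(OC)c(Br)c3)C(C(=O)OC)=C[C@@H]1[C@](OC)(O[Si](C)(C)C)[C@@H]2OC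
F5 | step 3 | methyl 2-(3-bromo-4-methoxybenzyl)-3,4-dimethoxy-4-(trimethylsilyloxy)cyclohexa-1,5-diene-1-carboxylate (racemic; 3-methoxy cis to 4-silyloxy; one enantiomer drawn) | COC(=O)C1=C(Cc2ccc(OC)c(Br)c2)[C@@H](OC)[C@@](OC)(O[Si](C)(C)C)C=C1
F6 | step 3 | methyl 2-(3-bromo-4-methoxybenzyl)-3,4-dimethoxybenzoate | COC(=O)c1ccc(OC)c(OC)c1Cc1ccc(OC)c(Br)c1
F7 | step 7 | methyl 5-bromo-2-[3-bromo-4-(tert-butyldimethylsilyloxy)benzyl]-3,4-bis(tert-butyldimethylsilyloxy)benzoate | COC(=O)c1cc(Br)c(O[Si](C)(C)C(C)(C)C)c(O[Si](C)(C)C(C)(C)C)c1Cc1ccc(O[Si](C)(C)C(C)(C)C)c(Br)c1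
F8 | step 7 | {5-bromo-2-[3-bromo-4-(tert-butyldimethylsilyloxy)benzyl]-3,4-bis(tert-butyldimethylsilyloxy)phenyl}methanol | OCc1cc(Br)c(O[Si](C)(C)C(C)(C)C)c(O[Si](C)(C)C(C)(C)C)c1Cc1ccc(O[Si](C)(C)C(C)(C)C)c(Br)c1
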